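The enabling feature is in γ-lactone ring B. Carbonyl C1 lies one methylene (C2) from C3, which carries one peroxide oxygen of 1,2-dioxane ring A (C3–C4–C5–C6–O–O), and C1 is esterified by the oxygen on neighbouring C4. The array C6–O–O–C3–C2–C1(=O)–O–C4 is what addition of a peroxide oxygen and CO across the vinyl group of a tertiary vinyl carbinol would leave.
Cuts: C8=C9 first (methyl ketone 22 + allylic phosphine oxide 29). Then O–C3, C2–C1 and C1–O(C4) together, which opens both rings to hydroperoxy vinyl carbinol 17 and CO. Then C2=C3 (methylenation), C6–OO (peroxidation of a C6=C7 alkene) and C4–C5 (enolate alkylation).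
Forward: lactate-derived allylic bromide 6 alkylates dioxolanone 9. The alkene is peroxidised and the ester carbon becomes the vinyl group. Rings A and B then close in one operation, and the phenyl-dienyl chain is joined last.
Stereochemistry: C4 comes from (R)-lactic acid by self-regeneration of the stereocentre. C6 forms without control in the radical peroxidation, so the 6R epimer is obtained by separation. C3 is set in the ring-closing step.
The (S)-lactate carbinol C8 only keeps the intermediates single diastereomers and is erased at ketone 22. E-C8=C9 comes from the Horner–Wittig step, E-C10=C11 from a [2,3] shift and E-C15=C16 from cross metathesis.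

Key step: step 13

Remark: labels C1–C16 are those of the target (C1 lactone carbonyl, C3 and C6 peroxide carbons, C16 styryl carbon) and are used for every intermediate; descriptors inside systematic names follow each compound's own numbering.

Step 1
Reactants: 1 ethyl (S)-lactate
Product: 2 ethyl (2S)-2-[(tert-butyldimethylsilyl)oxy]propanoate
Conditions: TBSCl, imidazole, DMF, 0 °C → rt
Reagents that add atoms: tert-butyldimethylsilyl chloride, CC(C)(C)[Si](C)(C)Cl
Why: Imidazole-promoted silyl ether formation on a secondary alcohol leaves the lactate stereocentre (future C8) untouched.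

Step 2
Reactants: 2 ethyl (2S)-2-[(tert-butyldimethylsilyl)oxy]propanoate
Product: 4 ethyl (2E,4S)-4-[(tert-butyldimethylsilyl)oxy]-2-methylpent-2-enoate, via silyloxy aldehyde 3 (not isolated)
Conditions: i-Bu2AlH (1.05 equiv), CH2Cl2, −78 °C; then Ph3P=C(CH3)CO2Et, −78 °C → rt
Reagents that add atoms: ethyl 2-(triphenyl-λ5-phosphanylidene)propanoate, CCOC(=O)C(C)=P(c1ccccc1)(c1ccccc1)c1ccccc1
Why: Partial ester reduction followed in the same flask by Wittig olefination with a stabilised α-branched ylide should give the E-trisubstituted enoate (future C6=C7) and avoids handling the volatile, epimerisable aldehyde.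

Step 3
Reactants: 4 ethyl (2E,4S)-4-[(tert-butyldimethylsilyl)oxy]-2-methylpent-2-enoate
Product: 5 (2E,4S)-4-[(tert-butyldimethylsilyl)oxy]-2-methylpent-2-en-1-ol
Conditions: i-Bu2AlH (2.2 equiv), CH2Cl2, −78 °C
Reagents that add atoms: none
Why: 1,2-Reduction of an enoate with an aluminium hydride gives the allylic alcohol without touching the alkene geometry or the silyl ether.

Step 4
Reactants: 5 (2E,4S)-4-[(tert-butyldimethylsilyl)oxy]-2-methylpent-2-en-1-ol
Product: 6 (2E,4S)-1-bromo-4-[(tert-butyldimethylsilyl)oxy]-2-methylpent-2-ene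
Conditions: CBr4, PPh3, CH2Cl2, 0 °C
Reagents that add atoms: carbon tetrabromide, BrC(Br)(Br)Br
Why: The Appel reaction converts a primary allylic alcohol into the bromide under neutral conditions, without allylic transposition or silyl loss.

Step 5
Reactants: 7 (R)-lactic acid; 8 pivalaldehyde
Product: 9 (2R,5R)-2-tert-butyl-5-methyl-1,3-dioxolan-4-one (cis)
Conditions: p-TsOH (cat.), pentane, reflux, Dean–Stark; recrystallisation from pentane, −78 °C
Reagents that add atoms: none
Why: Acid-catalysed acetalisation under thermodynamic control favours the cis-2,5-disubstituted dioxolanone and recrystallisation removes the trans isomer, so the acetal carbon stores the configuration of the lactic acid.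

Step 6
Reactants: 9 (2R,5R)-2-tert-butyl-5-methyl-1,3-dioxolan-4-one; 6 (2E,4S)-1-bromo-4-[(tert-butyldimethylsilyl)oxy]-2-methylpent-2-ene
Product: 11 (2R,5S)-2-tert-butyl-5-{(2E,4S)-4-[(tert-butyldimethylsilyl)oxy]-2-methylpent-2-en-1-yl}-5-methyl-1,3-dioxolan-4-one, via lithium enolate 10 (not isolated)
Conditions: LiN(i-Pr)2, THF, −78 °C; then 6, −78 → −40 °C
Reagents that add atoms: none
Why: In this Seebach alkylation (self-regeneration of the stereocentre) the planar enolate is attacked by the allylic bromide (SN2) on the face anti to the tert-butyl group, which forms C4–C5 and sets quaternary C4 with the allyl group in the place of the former hydrogen.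

Step 7
Reactants: 11 (2R,5S)-2-tert-butyl-5-{(2E,4S)-4-[(tert-butyldimethylsilyl)oxy]-2-methylpent-2-en-1-yl}-5-methyl-1,3-dioxolan-4-one
Product: 12 methyl (2S,4E,6S)-6-[(tert-butyldimethylsilyl)oxy]-2-hydroxy-2,4-dimethylhept-4-enoate
Conditions: NaOMe (0.2 equiv), MeOH, 0 °C → rt
Reagents that add atoms: methanol, CO
Why: Base-catalysed transesterification opens the acylal, the resulting hemiacetal sheds pivalaldehyde, and quaternary C4 cannot epimerise.

Step 8
Reactants: 12 methyl (2S,4E,6S)-6-[(tert-butyldimethylsilyl)oxy]-2-hydroxy-2,4-dimethylhept-4-enoate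
Product: 13 methyl (2S,4E,6S)-6-[(tert-butyldimethylsilyl)oxy]-2,4-dimethyl-2-[(triethylsilyl)oxy]hept-4-enoate
Conditions: TESOTf, 2,6-lutidine, CH2Cl2, 0 °C
Reagents that add atoms: triethylsilyl trifluoromethanesulfonate, CC[Si](CC)(CC)OS(=O)(=O)C(F)(F)F
Why: Silyl triflate silylation handles the hindered tertiary alcohol, and masking the C4 oxygen keeps an alkoxide from forming next to the silyl peroxide in steps 10 and 11.

Step 9
Reactants: 13 methyl (2S,4E,6S)-6-[(tert-butyldimethylsilyl)oxy]-2,4-dimethyl-2-[(triethylsilyl)oxy]hept-4-enoate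
Product: 14 methyl (2S,4R,6S)-6-[(tert-butyldimethylsilyl)oxy]-2,4-dimethyl-2-[(triethylsilyl)oxy]-4-[(triethylsilyl)peroxy]heptanoate
Conditions: Co(thd)2 (10 mol %; thd = 2,2,6,6-tetramethylheptane-3,5-dionate), O2 (1 atm), Et3SiH, ClCH2CH2Cl, rt; chromatographic separation of the C6 epimers
Reagents that add atoms: dioxygen, O=O; triethylsilane, CC[SiH](CC)CC
Why: In the Mukaiyama–Isayama peroxidation a cobalt hydride transfers hydrogen to C7, the tertiary C6 radical traps O2 and the peroxide is silylated (Markovnikov), but the acyclic radical has no facial bias, so both C6 epimers are expected and the 6R isomer must be isolated as one of two diastereomers defined by the fixed C4 and C8 centres.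

Step 10
Reactants: 14 methyl (2S,4R,6S)-6-[(tert-butyldimethylsilyl)oxy]-2,4-dimethyl-2-[(triethylsilyl)oxy]-4-[(triethylsilyl)peroxy]heptanoate
Product: 15 (2S,4R,6S)-6-[(tert-butyldimethylsilyl)oxy]-2,4-dimethyl-2-[(triethylsilyl)oxy]-4-[(triethylsilyl)peroxy]heptanal
Conditions: i-Bu2AlH (1.1 equiv), toluene, −78 °C
Reagents that add atoms: none
Why: Partial reduction of an α-silyloxy ester stops at the aldehyde because the tetrahedral aluminium intermediate is stable at −78 °C, a temperature at which hindered protected peroxides tolerate this hydride.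

Step 11
Reactants: 15 (2S,4R,6S)-6-[(tert-butyldimethylsilyl)oxy]-2,4-dimethyl-2-[(triethylsilyl)oxy]-4-[(triethylsilyl)peroxy]heptanal
Product: 16 (3S,5R,7S)-7-[(tert-butyldimethylsilyl)oxy]-3,5-dimethyl-3-[(triethylsilyl)oxy]-5-[(triethylsilyl)peroxy]oct-1-ene
Conditions: Ph3PCH3Br, KN(SiMe3)2, THF, 0 °C; then 15, −78 → 0 °C
Reagents that add atoms: methyltriphenylphosphonium bromide, C[P+](c1ccccc1)(c1ccccc1)c1ccccc1.[Br-]
Why: Wittig methylenation of a non-enolisable aldehyde installs C2, and olefination of aldehydes that carry a protected tertiary hydroperoxide with non-stabilised ylides at low temperature is established practice.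

Step 12
Reactants: 16 (3S,5R,7S)-7-[(tert-butyldimethylsilyl)oxy]-3,5-dimethyl-3-[(triethylsilyl)oxy]-5-[(triethylsilyl)peroxy]oct-1-ene
Product: 17 (3S,5R,7S)-7-[(tert-butyldimethylsilyl)oxy]-5-hydroperoxy-3,5-dimethyloct-1-en-3-ol
Conditions: HF·pyridine, pyridine, THF, 0 °C
Reagents that add atoms: none
Why: Buffered fluoride desilylation is graded by silyl bulk, so the very labile silyl peroxide and the triethylsilyl ether should fall well before the secondary tert-butyldimethylsilyl ether, under conditions too mild to ionise the tertiary allylic alcohol.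

Step 13
Reactants: 17 (3S,5R,7S)-7-[(tert-butyldimethylsilyl)oxy]-5-hydroperoxy-3,5-dimethyloct-1-en-3-ol
Product: 20 (3R,4aS,7aS)-3-{(2S)-2-[(tert-butyldimethylsilyl)oxy]propyl}-3,4a-dimethyl-7,7a-dihydro-4H-furo[3,2-c][1,2]dioxin-6-one (target labels 3S,4S,6R,8S), via alkylpalladium acetate 18 (not isolated), via acylpalladium acetate 19 (not isolated)
Conditions: Pd(OAc)2 (10 mol %), p-benzoquinone (2 equiv), CO (1 atm), AcOH–CH2Cl2 (1:1), rt
Reagents that add atoms: carbon monoxide, [C-]#[O+]
Why: Proposed new method: divalent palladium binds the only alkene of 17, the terminal oxygen of the C6 hydroperoxide adds anti to C3 and leaves the primary C2–Pd bond of 18, CO inserts to give acyl complex 19, the C4 hydroxyl attacks the acyl carbon to release 20 and zerovalent palladium, and benzoquinone with AcOH restores divalent palladium. The closest known reaction types are the palladium-catalysed cyclisation of unsaturated tertiary hydroperoxides to 1,2-dioxanes and the palladium-catalysed oxycarbonylative bicyclisation of pent-4-ene-1,3-diols to cis-fused bicyclic lactones; new here is a hydroperoxide nucleophile working under CO. Ring A closes 6-exo-trig (O–C3) and ring B closes 5-exo-trig by acyl substitution at C1 (C2–C1 from CO insertion, C1–O from the C4 hydroxyl). C3 is set by a chair-like transition state in which the C4 and C6 methyl groups and the palladium-bound vinyl group are equatorial and the C4 hydroxyl is axial, which places C2 gauche and cis to that hydroxyl and gives 3S; the C3 epimer would hold C2 and the hydroxyl trans-diaxial, could lactonise only through the chair with syn-diaxial methyl groups, and should revert because peroxypalladation is reversible. The step needs attack by the hydroperoxide and not the alcohol, 6-exo and not 7-endo closure, and CO insertion ahead of β-hydride loss: the allylic C4 hydroxyl could only form a three- or four-membered ring, the C8 oxygen is silylated and the C7–C8 handle is saturated, attack at the internal carbon C3 gives the smaller ring, and the CO atmosphere occupies the site that β-hydride elimination from 18 requires. Benzoquinone is chosen over copper salts because monovalent copper formed during turnover would cleave the hydroperoxide by one-electron reduction.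

Step 14
Reactants: 20 C8 silyl ether of the bicyclic peroxylactone
Product: 21 (3R,4aS,7aS)-3-[(2S)-2-hydroxypropyl]-3,4a-dimethyl-7,7a-dihydro-4H-furo[3,2-c][1,2]dioxin-6-one
Conditions: HF·pyridine, THF, 0 °C → rt
Reagents that add atoms: none
Why: Acidic fluoride desilylation frees the C8 alcohol and avoids basic fluoride, which could deprotonate C2 or C3–H and fragment the peroxylactone.

Step 15
Reactants: 21 (3R,4aS,7aS)-3-[(2S)-2-hydroxypropyl]-3,4a-dimethyl-7,7a-dihydro-4H-furo[3,2-c][1,2]dioxin-6-one
Product: 22 (3S,4aS,7aS)-3,4a-dimethyl-3-(2-oxopropyl)-7,7a-dihydro-4H-furo[3,2-c][1,2]dioxin-6-one (same spatial arrangement at C6; the descriptor changes only through CIP priority)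
Conditions: Dess–Martin periodinane, CH2Cl2, 0 °C → rt
Reagents that add atoms: none
Why: Dess–Martin oxidation is neutral and non-reducing, so the dialkyl peroxide and the lactone persist while the spectator C8 stereocentre is erased.

Step 16
Reactants: 23 styrene; 24 hex-5-en-1-ol
Product: 25 (5E)-6-phenylhex-5-en-1-ol
Conditions: second-generation Grubbs catalyst RuCl2(=CHPh)(PCy3)(SIMes) (2 mol %), styrene (3 equiv), CH2Cl2, 40 °C
Reagents that add atoms: none
Why: Olefin cross metathesis of an unhindered terminal alkene with styrene gives the conjugated E-styrenyl product (C15=C16) under thermodynamic control and tolerates the free alcohol.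

Step 17
Reactants: 25 (5E)-6-phenylhex-5-en-1-ol
Product: 26 (5E)-6-phenylhex-5-enal
Conditions: Dess–Martin periodinane, CH2Cl2, rt
Reagents that add atoms: none
Why: Dess–Martin oxidation takes the primary alcohol to the aldehyde without over-oxidation or alkene isomerisation.

Step 18
Reactants: 26 (5E)-6-phenylhex-5-enal
Product: 27 (7E)-8-phenylocta-1,7-dien-3-ol (racemic)
Conditions: CH2=CHMgBr, THF, −78 → 0 °C
Reagents that add atoms: vinylmagnesium bromide, C=C[Mg]Br
Why: Grignard 1,2-addition supplies C9 and C10, and the racemic carbinol centre is of no consequence because step 19 destroys it.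

Step 19
Reactants: 27 (7E)-8-phenylocta-1,7-dien-3-ol
Product: 29 [(2E,7E)-8-phenylocta-2,7-dien-1-yl]diphenylphosphine oxide, via allylic phosphinite 28 (not isolated)
Conditions: Ph2PCl, Et3N, toluene, 0 °C; then 100 °C
Reagents that add atoms: chlorodiphenylphosphine, ClP(c1ccccc1)c1ccccc1
Why: O-phosphinylation followed by the thermal [2,3]-sigmatropic phosphinite-to-phosphine-oxide rearrangement moves phosphorus to the terminal carbon C9, and the envelope transition state with the alkyl chain pseudo-equatorial gives E-C10=C11.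

Step 20
Reactants: 29 [(2E,7E)-8-phenylocta-2,7-dien-1-yl]diphenylphosphine oxide; 22 (3S,4aS,7aS)-3,4a-dimethyl-3-(2-oxopropyl)-7,7a-dihydro-4H-furo[3,2-c][1,2]dioxin-6-one
Product: 32 plakortolide H, via lithiated phosphine oxide 30 (not isolated), via lithium oxido adduct 31 (not isolated)
Conditions: 29 (1.2 equiv), n-BuLi (1.15 equiv), THF, −78 °C; then 22, −78 °C → rt
Reagents that add atoms: none
Why: In this Horner–Wittig olefination the lithiated allylic phosphine oxide adds through its α-carbon to the ketone faster at −78 °C than it deprotonates C2 or C7, the adduct loses diphenylphosphinate by syn-elimination on warming, and the size gap between the neopentyl-type C7 methylene and the C8 methyl group should place the dienyl chain trans to C7 (8E, any 8Z isomer to be removed by chromatography), while the other two alkene geometries are carried over from 29.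

Compound list
1 | ethyl (S)-lactate | CCOC(=O)[C@H](C)O | starting material
2 | ethyl (2S)-2-[(tert-butyldimethylsilyl)oxy]propanoate | CCOC(=O)[C@H](C)O[Si](C)(C)C(C)(C)C | intermediate
3 | (2S)-2-[(tert-butyldimethylsilyl)oxy]propanal | C[C@H](O[Si](C)(C)C(C)(C)C)C=O | intermediate
4 | ethyl (2E,4S)-4-[(tert-butyldimethylsilyl)oxy]-2-methylpent-2-enoate | CCOC(=O)/C(C)=C/[C@H](C)O[Si](C)(C)C(C)(C)C | intermediate
5 | (2E,4S)-4-[(tert-butyldimethylsilyl)oxy]-2-methylpent-2-en-1-ol | OC/C(C)=C/[C@H](C)O[Si](C)(C)C(C)(C)C | intermediate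
6 | (2E,4S)-1-bromo-4-[(tert-butyldimethylsilyl)oxy]-2-methylpent-2-ene | BrC/C(C)=C/[C@H](C)O[Si](C)(C)C(C)(C)C | intermediate
7 | (R)-lactic acid | C[C@@H](O)C(=O)O | starting material
8 | pivalaldehyde | CC(C)(C)C=O | starting material
9 | (2R,5R)-2-tert-butyl-5-methyl-1,3-dioxolan-4-one | C[C@H]1O[C@@H](C(C)(C)C)OC1=O | intermediate
10 | lithium (2R)-2-tert-butyl-5-methyl-1,3-dioxol-4-olate | CC1=C([O-])O[C@H](C(C)(C)C)O1.[Li+] | intermediate
11 | (2R,5S)-2-tert-butyl-5-{(2E,4S)-4-[(tert-butyldimethylsilyl)oxy]-2-methylpent-2-en-1-yl}-5-methyl-1,3-dioxolan-4-one | C[C@@]1(C/C(C)=C/[C@H](C)O[Si](C)(C)C(C)(C)C)O[C@@H](C(C)(C)C)OC1=O | intermediate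
12 | methyl (2S,4E,6S)-6-[(tert-butyldimethylsilyl)oxy]-2-hydroxy-2,4-dimethylhept-4-enoate | COC(=O)[C@@](C)(O)C/C(C)=C/[C@H](C)O[Si](C)(C)C(C)(C)C | intermediate
13 | methyl (2S,4E,6S)-6-[(tert-butyldimethylsilyl)oxy]-2,4-dimethyl-2-[(triethylsilyl)oxy]hept-4-enoate | COC(=O)[C@@](C)(O[Si](CC)(CC)CC)C/C(C)=C/[C@H](C)O[Si](C)(C)C(C)(C)C | intermediate
14 | methyl (2S,4R,6S)-6-[(tert-butyldimethylsilyl)oxy]-2,4-dimethyl-2-[(triethylsilyl)oxy]-4-[(triethylsilyl)peroxy]heptanoate | COC(=O)[C@@](C)(O[Si](CC)(CC)CC)C[C@](C)(OO[Si](CC)(CC)CC)C[C@H](C)O[Si](C)(C)C(C)(C)C | intermediate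
15 | (2S,4R,6S)-6-[(tert-butyldimethylsilyl)oxy]-2,4-dimethyl-2-[(triethylsilyl)oxy]-4-[(triethylsilyl)peroxy]heptanal | O=C[C@@](C)(O[Si](CC)(CC)CC)C[C@](C)(OO[Si](CC)(CC)CC)C[C@H](C)O[Si](C)(C)C(C)(C)C | intermediate
16 | (3S,5R,7S)-7-[(tert-butyldimethylsilyl)oxy]-3,5-dimethyl-3-[(triethylsilyl)oxy]-5-[(triethylsilyl)peroxy]oct-1-ene | C=C[C@@](C)(O[Si](CC)(CC)CC)C[C@](C)(OO[Si](CC)(CC)CC)C[C@H](C)O[Si](C)(C)C(C)(C)C | intermediate
17 | (3S,5R,7S)-7-[(tert-butyldimethylsilyl)oxy]-5-hydroperoxy-3,5-dimethyloct-1-en-3-ol | C=C[C@@](C)(O)C[C@](C)(OO)C[C@H](C)O[Si](C)(C)C(C)(C)C | intermediate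
18 | alkylpalladium acetate (ring A closed, C2–Pd bond, C4 hydroxyl free; 3R,4S,6R,8S) | C[C@@H](C[C@]1(C)C[C@](C)(O)[C@H](C[Pd]OC(C)=O)OO1)O[Si](C)(C)C(C)(C)C | intermediate
19 | acylpalladium acetate (ring A closed, C1(=O)–Pd bond, C4 hydroxyl free; 3S,4S,6R,8S) | C[C@@H](C[C@]1(C)C[C@](C)(O)[C@H](CC(=O)[Pd]OC(C)=O)OO1)O[Si](C)(C)C(C)(C)C | intermediate
20 | (3R,4aS,7aS)-3-{(2S)-2-[(tert-butyldimethylsilyl)oxy]propyl}-3,4a-dimethyl-7,7a-dihydro-4H-furo[3,2-c][1,2]dioxin-6-one | C[C@@H](C[C@]1(C)C[C@]2(C)OC(=O)C[C@@H]2OO1)O[Si](C)(C)C(C)(C)C | intermediate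
21 | (3R,4aS,7aS)-3-[(2S)-2-hydroxypropyl]-3,4a-dimethyl-7,7a-dihydro-4H-furo[3,2-c][1,2]dioxin-6-one | C[C@@H](C[C@]1(C)C[C@]2(C)OC(=O)C[C@@H]2OO1)O | intermediate
22 | (3S,4aS,7aS)-3,4a-dimethyl-3-(2-oxopropyl)-7,7a-dihydro-4H-furo[3,2-c][1,2]dioxin-6-one | CC(=O)C[C@]1(C)C[C@]2(C)OC(=O)C[C@@H]2OO1 | intermediate
23 | styrene | C=Cc1ccccc1 | starting material
24 | hex-5-en-1-ol | C=CCCCCO | starting material
25 | (5E)-6-phenylhex-5-en-1-ol | OCCCC/C=C/c1ccccc1 | intermediate
26 | (5E)-6-phenylhex-5-enal | O=CCCC/C=C/c1ccccc1 | intermediate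
27 | (7E)-8-phenylocta-1,7-dien-3-ol (racemic) | C=CC(O)CCC/C=C/c1ccccc1 | intermediate
28 | (7E)-8-phenylocta-1,7-dien-3-yl diphenylphosphinite (racemic) | C=CC(CCC/C=C/c1ccccc1)OP(c1ccccc1)c1ccccc1 | intermediate
29 | [(2E,7E)-8-phenylocta-2,7-dien-1-yl]diphenylphosphine oxide | O=P(C/C=C/CCC/C=C/c1ccccc1)(c1ccccc1)c1ccccc1 | intermediate
30 | lithium salt of 29 deprotonated at C9 | O=P(c1ccccc1)(c1ccccc1)[CH-]/C=C/CCC/C=C/c1ccccc1.[Li+] | intermediate
31 | lithium β-oxido phosphine oxide adduct of 30 and 22 (C8 and C9 not defined, mixture) | [Li+].[O-]C(C)(C[C@]1(C)C[C@]2(C)OC(=O)C[C@@H]2OO1)C(/C=C/CCC/C=C/c1ccccc1)P(=O)(c1ccccc1)c1ccccc1 | intermediate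
32 | plakortolide H (3S,4S,6R; 8E,10E,15E) | C/C(=C\C=C\CCC/C=C/c1ccccc1)C[C@]1(C)C[C@]2(C)OC(=O)C[C@@H]2OO1 | target

Total step count: 20. Longest linear sequence: 15 steps (steps 1–4, 6–15 and 20, from ethyl (S)-lactate).

Steps most likely to fail

1. Step 13.
- **What may go wrong:** The palladium-bound hydroperoxide may transfer oxygen to CO or to the alkene (Wacker-type ketone formation). Zerovalent palladium may insert into the O–O bond. β-Hydride elimination may overtake CO insertion.
- **Fallback:** It uses known chemistry, sets out from 15 and returns at 20.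
- Z-selective Still–Gennari olefination of 15 with methyl bis(2,2,2-trifluoroethyl)phosphonoacetate (KN(SiMe3)2, 18-crown-6, THF, −78 °C) would give the (Z)-enoate F1.
- HF·pyridine would then remove both triethylsilyl groups. The freed C4 hydroxyl would lactonise onto the Z-ester to give the hydroperoxy butenolide F2.
- Et2NH in CF3CH2OH would trigger intramolecular oxa-Michael addition of the hydroperoxide to C3. The C5 tether can only deliver oxygen to the face that gives the cis ring fusion of 20.

2. Step 20.
- **What may go wrong:** The β-peroxy ketone may enolise and lose the peroxide by E1cB. C2 may be deprotonated. The allyl anion may attack through its γ-carbon. Control of the C8=C9 geometry on a methyl ketone may be weak.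
- **Fallback:** It sets out from 22 and 26 and returns at 32.
- Boron-Wittig olefination of 22 with the far less basic lithiated CH2(Bpin)2 (lithium 2,2,6,6-tetramethylpiperidide, THF, −78 °C → rt) would give the (8E)-alkenyl pinacol boronate F3. Its geometric isomers can be separated before the chain is committed.
- Takai olefination of 26 (CrCl2, CHI3, THF, 0 °C) would give the (1E,6E)-1-iodo-7-phenylhepta-1,6-diene F4.
- Suzuki coupling of the two (Pd(PPh3)4, Ag2O, THF–H2O, rt) forms C9–C10 with retention of both geometries.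

3. Step 9.
- **What may go wrong:** Hydrogen-atom transfer to a trisubstituted alkene shielded by two silyl ethers may be slow. The absence of facial bias at the C6 radical makes everything depend on a separation that may be difficult in the flexible ester.
- **Fallback:** It sets out from 11 and returns at 17.
- The same cobalt peroxidation is moved to the less shielded, rigid dioxolanone to give the silylperoxy dioxolanone F5. There the acetal ring should widen the difference between the C6 epimers for chromatography or crystallisation.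
- i-Bu2AlH (−78 °C) would reduce F5 to the lactol F6.
- Excess Ph3P=CH2 would open the lactol, which sheds pivalaldehyde, and methylenate the released aldehyde to the vinyl carbinol silyl peroxide F7.
- HF·pyridine would then cleave the silyl peroxide to give 17. This also bypasses steps 7, 8 and 10.

Further compounds
F1 | step 13 | methyl (2Z,4S,6R,8S)-8-[(tert-butyldimethylsilyl)oxy]-4,6-dimethyl-4-[(triethylsilyl)oxy]-6-[(triethylsilyl)peroxy]non-2-enoate | COC(=O)/C=C\[C@@](C)(O[Si](CC)(CC)CC)C[C@](C)(OO[Si](CC)(CC)CC)C[C@H](C)O[Si](C)(C)C(C)(C)C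
F2 | step 13 | (5S)-5-{(2R,4S)-4-[(tert-butyldimethylsilyl)oxy]-2-hydroperoxy-2-methylpentyl}-5-methylfuran-2(5H)-one | C[C@@H](C[C@@](C)(OO)C[C@]1(C)OC(=O)C=C1)O[Si](C)(C)C(C)(C)C
F3 | step 20 | (8E)-alkenyl pinacol boronate of the peroxylactone core (Bpin on C9; 3S,4S,6R) | C/C(=C\B3OC(C)(C)C(C)(C)O3)C[C@]1(C)C[C@]2(C)OC(=O)C[C@@H]2OO1
F4 | step 20 | (1E,6E)-1-iodo-7-phenylhepta-1,6-diene | I/C=C/CCC/C=C/c1ccccc1
F5 | step 9 | (2R,5S)-2-tert-butyl-5-{(2R,4S)-4-[(tert-butyldimethylsilyl)oxy]-2-methyl-2-[(triethylsilyl)peroxy]pentyl}-5-methyl-1,3-dioxolan-4-one | C[C@@]1(C[C@](C)(OO[Si](CC)(CC)CC)C[C@H](C)O[Si](C)(C)C(C)(C)C)O[C@@H](C(C)(C)C)OC1=O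
F6 | step 9 | lactol of F5 (1,3-dioxolan-4-ol, anomeric mixture) | C[C@@]1(C[C@](C)(OO[Si](CC)(CC)CC)C[C@H](C)O[Si](C)(C)C(C)(C)C)O[C@@H](C(C)(C)C)OC1O
F7 | step 9 | (3S,5R,7S)-7-[(tert-butyldimethylsilyl)oxy]-3,5-dimethyl-5-[(triethylsilyl)peroxy]oct-1-en-3-ol | C=C[C@@](C)(O)C[C@](C)(OO[Si](CC)(CC)CC)C[C@H](C)O[Si](C)(C)C(C)(C)C
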